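**Retrosynthetic overview**
1. Feature: ring A is a fully substituted phloroglucinol. Its oxygens on C5, C7 and C8a alternate with the carbon substituents on C4a (acyl C4), C6 (prenyl) and C8 (methyl), so it is a folded triketide. If O1 is bound to C2 and C8a as the enol ether of a dihydropyranone (ring C) before ring A exists, C6 and C8 can no longer be interchanged.
2. Target ⇒ 4'-O-MOM flavanone (acidic methanolysis) ⇒ C5–C6 Dieckmann disconnection of ring A ⇒ dihydropyranone with the ester (future C5) on C4a and the chain C8(Me)–C7(=O)–C6H2–prenyl on C8a.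
3. That keto ester ⇒ C7–C8 vinylogous Claisen acylation ⇒ 6-ethyl dihydropyranone ester + 5-methylhex-4-enoyl imidazolide.
4. 6-Ethyl dihydropyranone ⇒ C4a–C8a and O1–C8a condensation with a propionamide acetal ⇒ (S)-δ-hydroxy-β-keto ester ⇒ C2–C3 asymmetric vinylogous Mukaiyama aldol ⇒ MOM-protected 4-hydroxybenzaldehyde + bis-silyl dienolate of methyl acetoacetate.
5. Ring order: B (bought), C (step 6), A (step 9). C2 is set in step 4 and no later step breaks a bond to it.

Key step: step 9

Remark: the labels O1 and C2 to C8a are those of the flavanone and are used for the same atoms in every precursor.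
Assumption: with aromatic aldehydes the (S)-BINOL/Ti(OiPr)4 catalyst is taken to send the nucleophile to the Si face and give the S carbinol. If the sense proves opposite, (R)-BINOL is used and nothing else changes.
Remark: 17 should form as a mixture of C8 epimers and enol tautomers. This is of no consequence because C8 becomes an arene carbon in step 9.

Step 1
Reactants: 1 4-hydroxybenzaldehyde
Product: 2 4-(methoxymethoxy)benzaldehyde
Conditions: MOMCl, iPr2NEt, CH2Cl2, 0 °C to rt
Reagents that add atoms: chloromethyl methyl ether, COCCl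
Why: Williamson-type O-alkylation of the phenol by the reactive α-chloro ether gives the MOM acetal, which is inert to the titanium catalyst, the amide bases and the enolates used later.

Step 2
Reactants: 3 methyl acetoacetate
Product: 4 methyl 3-(trimethylsilyloxy)but-2-enoate (E/Z mixture)
Conditions: TMSCl, Et3N, hexane, rt
Reagents that add atoms: chlorotrimethylsilane, C[Si](C)(C)Cl
Why: O-silylation of the enol of the β-keto ester under amine base is the standard first stage towards the bis-silyl dienolate.

Step 3
Reactants: 4 methyl 3-(trimethylsilyloxy)but-2-enoate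
Product: 6 1-methoxy-1,3-bis(trimethylsilyloxy)buta-1,3-diene, via lithium dienolate 5 (not isolated)
Conditions: LiN(iPr)2, THF, −78 °C; TMSCl, −78 to 0 °C
Reagents that add atoms: chlorotrimethylsilane, C[Si](C)(C)Cl
Why: Kinetic γ-deprotonation of the vinylogous ester gives dienolate 5, which is silylated on oxygen to the known masked acetoacetate dianion.

Step 4
Reactants: 2 4-(methoxymethoxy)benzaldehyde; 6 1-methoxy-1,3-bis(trimethylsilyloxy)buta-1,3-diene
Product: 8 methyl (5S)-5-hydroxy-5-[4-(methoxymethoxy)phenyl]-3-oxopentanoate, via bis-silyl aldol adduct 7 (not isolated)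
Conditions: (S)-BINOL (10 mol %), Ti(OiPr)4 (10 mol %), 4 Å molecular sieves, THF, −78 °C to rt; then PPTS (cat.), MeOH, 0 °C
Reagents that add atoms: none
Why: In this catalytic asymmetric vinylogous Mukaiyama aldol reaction the BINOL–titanium complex binds the aldehyde and the γ-terminus of the dienolate attacks its Si face, which sets C2 as S, and cold buffered methanolysis strips both silyl groups of 7 without harming the MOM ether or the electron-rich benzylic carbinol.

Step 5
Reactants: 9 N,N-dimethylpropanamide
Product: 11 1,1-dimethoxy-N,N-dimethylpropan-1-amine, via methoxyiminium methyl sulfate 10 (not isolated)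
Conditions: Me2SO4, neat, 80 °C; then NaOMe, MeOH, 0 °C to rt; distillation
Reagents that add atoms: dimethyl sulfate, COS(=O)(=O)OC; sodium methoxide, C[O-].[Na+]
Why: O-methylation of the amide followed by addition of methoxide to the iminium carbon of 10 is the standard preparation of amide acetals.

Step 6
Reactants: 8 methyl (5S)-5-hydroxy-5-[4-(methoxymethoxy)phenyl]-3-oxopentanoate; 11 1,1-dimethoxy-N,N-dimethylpropan-1-amine
Product: 13 methyl (2S)-6-ethyl-2-[4-(methoxymethoxy)phenyl]-4-oxo-3,4-dihydro-2H-pyran-5-carboxylate, via enaminone 12 (not isolated)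
Conditions: toluene, rt
Reagents that add atoms: none
Why: In this Maitland–Japp-type condensation, known for δ-hydroxy-β-keto esters, the active methylene C4a attacks the alkoxyiminium form of 11 to give enaminone 12 and the C2 hydroxyl then displaces dimethylamine at C8a by conjugate addition–elimination, so ring C closes through oxygen without acid and without an O-acylation that would invite β-elimination, and the C2–O bond and its S configuration stay intact.

Step 7
Reactants: 14 5-methylhex-4-enoic acid
Product: 15 1-(imidazol-1-yl)-5-methylhex-4-en-1-one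
Conditions: 1,1'-carbonyldiimidazole, THF, rt
Reagents that add atoms: 1,1'-carbonyldiimidazole, O=C(n1ccnc1)n1ccnc1
Why: Carboxyl activation by carbonyldiimidazole gives the N-acylimidazole with loss of CO2 and imidazole, a mild acyl donor that favours C-acylation of enolates and leaves the trisubstituted alkene alone.

Step 8
Reactants: 13 methyl (2S)-6-ethyl-2-[4-(methoxymethoxy)phenyl]-4-oxo-3,4-dihydro-2H-pyran-5-carboxylate; 15 1-(imidazol-1-yl)-5-methylhex-4-en-1-one
Product: 17 methyl (2S)-2-[4-(methoxymethoxy)phenyl]-6-(7-methyl-3-oxooct-6-en-2-yl)-4-oxo-3,4-dihydro-2H-pyran-5-carboxylate, via lithium dienolate 16 (not isolated)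
Conditions: 13 added to LiN(SiMe3)2 (2.1 equiv), THF, −78 °C; 15, −78 to −40 °C; AcOH, −78 °C
Reagents that add atoms: none
Why: In this vinylogous Claisen acylation the CH2 of the 6-ethyl group, activated through C8a=C4a by both the ketone and the ester, is by far the most acidic site, so the equilibrating silylamide gives extended dienolate 16 rather than the C3 enolate, acylation at the fully substituted C4a is reversible, and the second equivalent of base drains γ-product 17 as its stabilised C8 anion, as in the γ-acylation of 6-alkyl-1,3-dioxin-4-one and 2-methylchromone dienolates.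

Step 9
Reactants: 17 methyl (2S)-2-[4-(methoxymethoxy)phenyl]-6-(7-methyl-3-oxooct-6-en-2-yl)-4-oxo-3,4-dihydro-2H-pyran-5-carboxylate
Product: 20 (2S)-5,7-dihydroxy-2-[4-(methoxymethoxy)phenyl]-8-methyl-6-(3-methylbut-2-enyl)chroman-4-one, via dilithium dianion 18 (not isolated), via trione tautomer 19 (not isolated)
Conditions: 17 added to LiN(iPr)2 (2.3 equiv), THF, −78 °C, then to −20 °C; AcOH (3 equiv), −78 °C
Reagents that add atoms: none
Why: Proposed new method: LiN(iPr)2 first removes the doubly activated C8–H and a second equivalent then takes a C6–H beside the C7 ketone; the C6 terminus of dianion 18 adds to the ester carbonyl that the ring holds cis to the side chain across the C4a–C8a bond, methoxide leaves to give trione 19, and the freed methoxide deprotonates C6 so that 19 tautomerises irreversibly to the phloroglucinol. The closest known reactions are the Claisen folding of 3,5,7-trioxo esters to acylphloroglucinols and the Dieckmann closure of 2-(2-oxoalkyl)benzoates to naphthalene-1,3-diols, but a chain masked as a dihydropyranone has not been closed in this way. Ring A closes in the 6-(enolendo)-exo-trig mode. No stereocentre is created: the C8 centre of 17 disappears and C2 is only carried through. The step needs C6 rather than C3 as the site of the second metalation, because a C3 carbanion would expel O1 by E1cB and erase C2; this is secured by the first deprotonation, which makes the C4 carbonyl part of an enolate and lowers the acidity of C3–H while C7 keeps ketone character, by the easier access to the acyclic C6 methylene and by the low temperature, whereas an amine with a magnesium salt would stop at the C8 anion. It also needs carbon rather than the C7 enolate oxygen to be acylated, since O1 ties up only the C8a oxygen and a 2-pyranone can still form through O7; the dianion reacts at its most nucleophilic carbon terminus, the ester is twisted out of conjugation with the C8 anion by its two flanking substituents and stays electrophilic, and any lactone is reopened by lithium methoxide whereas the arene cannot revert.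

Step 10
Reactants: 20 (2S)-5,7-dihydroxy-2-[4-(methoxymethoxy)phenyl]-8-methyl-6-(3-methylbut-2-enyl)chroman-4-one
Product: 21 (2S)-5,7-dihydroxy-2-(4-hydroxyphenyl)-8-methyl-6-(3-methylbut-2-enyl)chroman-4-one
Conditions: aq HCl (3 M)/MeOH 1:9, rt, followed closely; NaHCO3 quench
Reagents that add atoms: none
Why: Acid-catalysed acetal exchange with methanol cleaves the aryl MOM ether under conditions in routine use for prenylated flavanones, because dilute acid at room temperature neither adds the flanking phenols to the prenyl alkene nor opens ring C, so C2 stays S.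

**Compound list**
1 | 4-hydroxybenzaldehyde | O=Cc1ccc(O)cc1 | starting material
2 | 4-(methoxymethoxy)benzaldehyde | COCOc1ccc(C=O)cc1 | intermediate
3 | methyl acetoacetate | CC(=O)CC(=O)OC | starting material
4 | methyl 3-(trimethylsilyloxy)but-2-enoate (E/Z mixture) | COC(=O)C=C(C)O[Si](C)(C)C | intermediate
5 | lithium 1-methoxy-3-(trimethylsilyloxy)buta-1,3-dien-1-olate (not isolated) | [Li+].COC([O-])=CC(=C)O[Si](C)(C)C | intermediate
6 | 1-methoxy-1,3-bis(trimethylsilyloxy)buta-1,3-diene | COC(O[Si](C)(C)C)=CC(=C)O[Si](C)(C)C | intermediate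
7 | methyl (5S)-5-[4-(methoxymethoxy)phenyl]-3,5-bis(trimethylsilyloxy)pent-2-enoate (not isolated) | COC(=O)C=C(O[Si](C)(C)C)C[C@H](O[Si](C)(C)C)c1ccc(OCOC)cc1 | intermediate
8 | methyl (5S)-5-hydroxy-5-[4-(methoxymethoxy)phenyl]-3-oxopentanoate | COC(=O)CC(=O)C[C@H](O)c1ccc(OCOC)cc1 | intermediate
9 | N,N-dimethylpropanamide | CCC(=O)N(C)C | starting material
10 | (1-methoxypropylidene)dimethylammonium methyl sulfate (not isolated) | CCC(OC)=[N+](C)C.COS(=O)(=O)[O-] | intermediate
11 | 1,1-dimethoxy-N,N-dimethylpropan-1-amine | CCC(OC)(OC)N(C)C | intermediate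
12 | methyl (5S)-2-[1-(dimethylamino)propylidene]-5-hydroxy-5-[4-(methoxymethoxy)phenyl]-3-oxopentanoate (not isolated) | CCC(N(C)C)=C(C(=O)OC)C(=O)C[C@H](O)c1ccc(OCOC)cc1 | intermediate
13 | methyl (2S)-6-ethyl-2-[4-(methoxymethoxy)phenyl]-4-oxo-3,4-dihydro-2H-pyran-5-carboxylate | COC(=O)C1=C(CC)O[C@H](c2ccc(OCOC)cc2)CC1=O | intermediate
14 | 5-methylhex-4-enoic acid | CC(C)=CCCC(=O)O | starting material
15 | 1-(imidazol-1-yl)-5-methylhex-4-en-1-one | CC(C)=CCCC(=O)n1ccnc1 | intermediate
16 | lithium (2S)-6-ethylidene-5-(methoxycarbonyl)-2-[4-(methoxymethoxy)phenyl]-3,6-dihydro-2H-pyran-4-olate (not isolated) | [Li+].CC=C1O[C@H](c2ccc(OCOC)cc2)CC([O-])=C1C(=O)OC | intermediate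
17 | methyl (2S)-2-[4-(methoxymethoxy)phenyl]-6-(7-methyl-3-oxooct-6-en-2-yl)-4-oxo-3,4-dihydro-2H-pyran-5-carboxylate (C8 epimers) | COC(=O)C1=C(C(C)C(=O)CCC=C(C)C)O[C@H](c2ccc(OCOC)cc2)CC1=O | intermediate
18 | dilithium dianion of 17 (C4 oxide with C8=C8a, C7 oxide with C6=C7; not isolated) | [Li+].[Li+].COC(=O)C1=C([O-])C[C@@H](c2ccc(OCOC)cc2)OC1=C(C)C([O-])=CCC=C(C)C | intermediate
19 | (2S)-2-[4-(methoxymethoxy)phenyl]-8-methyl-6-(3-methylbut-2-enyl)-2,3-dihydro-4H-chromene-4,5,7(6H,8H)-trione (not isolated) | CC(C)=CCC1C(=O)C(C)C2=C(C1=O)C(=O)C[C@@H](c1ccc(OCOC)cc1)O2 | intermediate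
20 | (2S)-5,7-dihydroxy-2-[4-(methoxymethoxy)phenyl]-8-methyl-6-(3-methylbut-2-enyl)chroman-4-one | CC(C)=CCc1c(O)c(C)c2c(c1O)C(=O)C[C@@H](c1ccc(OCOC)cc1)O2 | intermediate
21 | (2S)-5,7-dihydroxy-2-(4-hydroxyphenyl)-8-methyl-6-(3-methylbut-2-enyl)chroman-4-one | CC(C)=CCc1c(O)c(C)c2c(c1O)C(=O)C[C@@H](c1ccc(O)cc1)O2 | target

Total step count: 10. Longest linear sequence: 7 steps (steps 2, 3, 4, 6, 8, 9, 10, from 3 to 21).

**Steps most likely to fail**

**Step 9 (Proposed new method).**
- What may go wrong:
  - The second metalation may occur at C3. Ring C then opens by E1cB, and both the C2 configuration and the O1 lock are lost.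
  - The ester, still partly conjugated with the C8 anion, may be too poor an electrophile, so the dianion simply persists.
  - Acylation through the C7 enolate oxygen may outrun C6 and divert material into lactonisation.
- Fallback (known chemistry, ring A taken as a ready-made arene, ring C closed last). It sets out from 2 and comes back at 21. Commercial 2,4,6-trihydroxy-3-methylacetophenone is treated with MOMCl (2.2 equiv) and iPr2NEt. This should leave free only the hydroxyl that is chelated to the ketone and flanked by the methyl group, giving 1-[2-hydroxy-4,6-bis(methoxymethoxy)-3-methylphenyl]ethanone F1. O-Alkylation with prenyl bromide and K2CO3 in acetone gives 1-[4,6-bis(methoxymethoxy)-3-methyl-2-(3-methylbut-2-enyloxy)phenyl]ethanone F2. Heating in N,N-diethylaniline at about 200 °C brings about a Claisen–Cope (para-Claisen) rearrangement, since both ortho positions are blocked. The prenyl group ends up between the two MOM ethers in 1-[2-hydroxy-4,6-bis(methoxymethoxy)-3-methyl-5-(3-methylbut-2-enyl)phenyl]ethanone F3, whose single free hydroxyl next to the methyl group now fixes the regiochemistry of ring C. Claisen–Schmidt condensation of F3 with 2 (KOH, EtOH) gives (E)-1-[2-hydroxy-4,6-bis(methoxymethoxy)-3-methyl-5-(3-methylbut-2-enyl)phenyl]-3-[4-(methoxymethoxy)phenyl]prop-2-en-1-one F4. NaOAc in refluxing EtOH closes ring C by oxa-Michael addition to racemic 5,7-bis(methoxymethoxy)-2-[4-(methoxymethoxy)phenyl]-8-methyl-6-(3-methylbut-2-enyl)chroman-4-one F5. Preparative HPLC on a chiral stationary phase delivers (2S)-5,7-bis(methoxymethoxy)-2-[4-(methoxymethoxy)phenyl]-8-methyl-6-(3-methylbut-2-enyl)chroman-4-one F6. The conditions of step 10 then remove all three MOM groups to give 21. The cost is that half the material is lost in the resolution.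

**Step 8.**
- What may go wrong:
  - Kinetic deprotonation at C3 may compete.
  - The hindered secondary γ-carbanion may acylate slowly, or the dienolate may react on oxygen.
  - Proton transfer from the product may stall conversion.
- Fallback (acylate a primary terminus, install the C8 methyl last). It sets out from 8 and 15 and comes back at 17. Compound 8 is condensed with commercial N,N-dimethylacetamide dimethyl acetal (toluene, rt) to give methyl (2S)-2-[4-(methoxymethoxy)phenyl]-6-methyl-4-oxo-3,4-dihydro-2H-pyran-5-carboxylate F7. Its unhindered primary dienolate (LiN(SiMe3)2, 2.1 equiv, THF, −78 °C) is acylated with 15 to give methyl (2S)-2-[4-(methoxymethoxy)phenyl]-6-(6-methyl-2-oxohept-5-enyl)-4-oxo-3,4-dihydro-2H-pyran-5-carboxylate F8. C-Alkylation of the doubly activated C8 methylene (K2CO3, MeI, acetone, rt) then gives 17.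

**Step 6.**
- What may go wrong: slow condensation of the more hindered propionamide acetal may let base-induced lactonisation of the δ-hydroxy ester, or dehydration of the benzylic aldol unit, take over.
- Fallback (stepwise C-acylation, then cyclodehydration). It sets out from 8 and comes back at 13. Silylation (TESCl, imidazole, CH2Cl2, 0 °C) gives methyl (5S)-5-[4-(methoxymethoxy)phenyl]-3-oxo-5-(triethylsilyloxy)pentanoate F9. C-Acylation of its magnesium chelate (MgCl2, pyridine, propanoyl chloride, CH2Cl2, 0 °C) gives methyl (5S)-5-[4-(methoxymethoxy)phenyl]-3-oxo-2-propanoyl-5-(triethylsilyloxy)pentanoate F10. HF·pyridine buffered with pyridine (THF, 0 °C to rt) removes the silyl group, the freed hydroxyl condenses with the propanoyl carbonyl, and loss of water gives 13.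

**Further compounds**
F1 | step 9 | 1-[2-hydroxy-4,6-bis(methoxymethoxy)-3-methylphenyl]ethanone | CC(=O)c1c(O)c(C)c(OCOC)cc1OCOC
F2 | step 9 | 1-[4,6-bis(methoxymethoxy)-3-methyl-2-(3-methylbut-2-enyloxy)phenyl]ethanone | CC(=O)c1c(OCC=C(C)C)c(C)c(OCOC)cc1OCOC
F3 | step 9 | 1-[2-hydroxy-4,6-bis(methoxymethoxy)-3-methyl-5-(3-methylbut-2-enyl)phenyl]ethanone | CC(=O)c1c(O)c(C)c(OCOC)c(CC=C(C)C)c1OCOC
F4 | step 9 | (E)-1-[2-hydroxy-4,6-bis(methoxymethoxy)-3-methyl-5-(3-methylbut-2-enyl)phenyl]-3-[4-(methoxymethoxy)phenyl]prop-2-en-1-one | COCOc1ccc(/C=C/C(=O)c2c(O)c(C)c(OCOC)c(CC=C(C)C)c2OCOC)cc1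
F5 | step 9 | racemic 5,7-bis(methoxymethoxy)-2-[4-(methoxymethoxy)phenyl]-8-methyl-6-(3-methylbut-2-enyl)chroman-4-one | CC(C)=CCc1c(OCOC)c(C)c2OC(c3ccc(OCOC)cc3)CC(=O)c2c1OCOC
F6 | step 9 | (2S)-5,7-bis(methoxymethoxy)-2-[4-(methoxymethoxy)phenyl]-8-methyl-6-(3-methylbut-2-enyl)chroman-4-one | CC(C)=CCc1c(OCOC)c(C)c2O[C@H](c3ccc(OCOC)cc3)CC(=O)c2c1OCOC
F7 | step 8 | methyl (2S)-2-[4-(methoxymethoxy)phenyl]-6-methyl-4-oxo-3,4-dihydro-2H-pyran-5-carboxylate | COC(=O)C1=C(C)O[C@H](c2ccc(OCOC)cc2)CC1=O
F8 | step 8 | methyl (2S)-2-[4-(methoxymethoxy)phenyl]-6-(6-methyl-2-oxohept-5-enyl)-4-oxo-3,4-dihydro-2H-pyran-5-carboxylate | COC(=O)C1=C(CC(=O)CCC=C(C)C)O[C@H](c2ccc(OCOC)cc2)CC1=O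
F9 | step 6 | methyl (5S)-5-[4-(methoxymethoxy)phenyl]-3-oxo-5-(triethylsilyloxy)pentanoate | COC(=O)CC(=O)C[C@H](O[Si](CC)(CC)CC)c1ccc(OCOC)cc1
F10 | step 6 | methyl (5S)-5-[4-(methoxymethoxy)phenyl]-3-oxo-2-propanoyl-5-(triethylsilyloxy)pentanoate | CCC(=O)C(C(=O)OC)C(=O)C[C@H](O[Si](CC)(CC)CC)c1ccc(OCOC)cc1
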